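**Retrosynthetic overview**
- Target 8 comes from aryl acetate 7 by methanolysis; 7 comes from the cyclic diarylbromonium salt 6, opened by acetate at C1 of ring A.
- Salt 6 comes from 2-(pentabromophenoxy)aniline 4 by diazotisation and loss of N2; this forms the C2'–Br bond and the only new ring.
- Amine 4 comes from nitro ether 3, made from pentabromophenol 1 and 1-fluoro-2-nitrobenzene 2 by SNAr and nitro reduction.
- Feature used: the C1–OH of ring A and the C2'–Br of ring B both sit ortho to the bridging ether oxygen (on C2 and C1'). A bromine that starts on C1 can therefore be passed to C2' through a six-membered ring O–C1'–C2'–Br–C1–C2, and C1 is then free to take oxygen.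
- Ring order: both benzene rings are bought; the oxygen- and bromine-bridged six-membered ring is the only ring formed (step 3) and is opened again in step 4.

Key step: step 3

Assumption: the target has no stereocentre and the diaryl ether rotates freely, so no stereocontrol is needed. Ring A is the tetrabromophenol ring (C1 bears OH, C2 the ether oxygen, C3–C6 bromine); ring B is the bromophenyl ring (C1' on oxygen, C2' bearing bromine).

Step 1
Reactants: 1 pentabromophenol; 2 1-fluoro-2-nitrobenzene
Product: 3 1,2,3,4,5-pentabromo-6-(2-nitrophenoxy)benzene
Conditions: K2CO3, DMF, 100 °C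
Reagents that add atoms: none
Why: Nucleophilic aromatic substitution by addition–elimination, in which the ortho nitro group and the fluoride leaving group make the C–F carbon electrophilic enough to accept the hindered, weakly nucleophilic pentabromophenoxide.

Step 2
Reactants: 3 1,2,3,4,5-pentabromo-6-(2-nitrophenoxy)benzene
Product: 4 2-(pentabromophenoxy)aniline
Conditions: Fe powder, AcOH/EtOH, 70 °C
Reagents that add atoms: none
Why: Dissolving-metal (Béchamp-type) reduction of the nitro group by electron transfer from iron, which leaves aryl–Br bonds intact where catalytic hydrogenation would not, and whose acidic medium keeps the new amine from attacking ring A.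

Step 3
Reactants: 4 2-(pentabromophenoxy)aniline
Product: 6 1,2,3,4-tetrabromodibenzo[b,e][1,4]oxabrominin-10-ium tetrafluoroborate, via 2-(pentabromophenoxy)benzenediazonium tetrafluoroborate 5 (not isolated)
Conditions: NOBF4 (1.1 equiv), 3 Å MS, dry ClCH2CH2Cl/MeCN (9:1), −30 to 0 °C; then 60 °C until N2 evolution ends; precipitation with Et2O
Reagents that add atoms: nitrosonium tetrafluoroborate, N#[O+].F[B-](F)(F)F
Why: Proposed new method: NOBF4 turns the amine into diazonium salt 5, which on warming should lose N2 heterolytically to leave a σ-aryl cation at C2' of ring B; an in-plane lone pair of an ortho bromine of ring A, held close by the ether bridge, captures the cation and forms the C2'–Br bond. The closest known reaction type is the dediazoniative closure of 2'-bromobiphenyl-2-diazonium salts to five-membered cyclic diarylbromonium salts; new here are the ether bridge, the six-membered ring and the perbrominated donor ring. The one ring is closed by attack of a heteroatom lone pair on a carbocation and consists of O, C1', C2', Br, C1 and C2; the bromine becomes trivalent and no stereocentre is formed. The two ortho bromines of the pentabromophenyl group are equivalent, so only one bromonium salt can form. The step needs bromine capture to outrun fluoride transfer from BF4-, capture by water or nitrile, attack on a ring A carbon (dibenzofuran-type closure) and homolytic reduction of the diazonium ion. The short tether puts a bromine donor next to the cation in every rotamer, the four further bromines make the ring A carbons too electron-poor to compete, and the medium is kept dry, copper-free and poor in nucleophiles.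

Step 4
Reactants: 6 1,2,3,4-tetrabromodibenzo[b,e][1,4]oxabrominin-10-ium tetrafluoroborate
Product: 7 2,3,4,5-tetrabromo-6-(2-bromophenoxy)phenyl acetate
Conditions: CsOAc (2 equiv), AcOH (5 equiv), MeCN, 25 to 50 °C
Reagents that add atoms: caesium acetate, CC(=O)[O-].[Cs+]
Why: Uncatalysed aryl transfer from a diarylbromonium salt to a carboxylate (ipso substitution by ligand coupling at trivalent bromine, as in arylations by diarylbromonium and diaryliodonium salts) should occur at C1 of ring A, the carbon made electrophilic by four bromines and flanked by two ortho substituents, with the neutral 2-bromophenoxy unit as leaving group, while the AcOH buffer keeps acetate from deprotonating C3' of ring B.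

Step 5
Reactants: 7 2,3,4,5-tetrabromo-6-(2-bromophenoxy)phenyl acetate
Product: 8 3,4,5,6-tetrabromo-2-(2-bromophenoxy)phenol
Conditions: K2CO3 (1.2 equiv), MeOH/THF, 0 °C to rt; then 1 M HCl
Reagents that add atoms: none
Why: Base-mediated transesterification of an electron-poor aryl acetate with methanol is fast at room temperature and touches neither the aryl bromides nor the diaryl ether.

**Compound list**
1 | pentabromophenol | Oc1c(Br)c(Br)c(Br)c(Br)c1Br | starting material
2 | 1-fluoro-2-nitrobenzene | O=[N+]([O-])c1ccccc1F | starting material
3 | 1,2,3,4,5-pentabromo-6-(2-nitrophenoxy)benzene | O=[N+]([O-])c1ccccc1Oc1c(Br)c(Br)c(Br)c(Br)c1Br | intermediate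
4 | 2-(pentabromophenoxy)aniline | Nc1ccccc1Oc1c(Br)c(Br)c(Br)c(Br)c1Br | intermediate
5 | 2-(pentabromophenoxy)benzenediazonium tetrafluoroborate | N#[N+]c1ccccc1Oc1c(Br)c(Br)c(Br)c(Br)c1Br.F[B-](F)(F)F | intermediate
6 | 1,2,3,4-tetrabromodibenzo[b,e][1,4]oxabrominin-10-ium tetrafluoroborate (six-membered ring of the ether O, the cationic Br and two carbons of each benzene ring; four Br on ring A) | Brc1c(Br)c(Br)c(Br)c2[Br+]c3ccccc3Oc12.F[B-](F)(F)F | intermediate
7 | 2,3,4,5-tetrabromo-6-(2-bromophenoxy)phenyl acetate | CC(=O)Oc1c(Br)c(Br)c(Br)c(Br)c1Oc1ccccc1Br | intermediate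
8 | 3,4,5,6-tetrabromo-2-(2-bromophenoxy)phenol | Oc1c(Br)c(Br)c(Br)c(Br)c1Oc1ccccc1Br | target

Total step count: 5
Longest linear sequence: 5

**Steps most likely to fail**

Step 3 (proposed new method). The aryl cation may be intercepted before the ring A bromine reaches it: by fluoride from BF4-, by the water released in the diazotisation, or by the nitrile. Alternatively the diazonium ion may be reduced to the aryl radical, and the transposition is lost. The fallback uses known chemistry only and gives up the bromine transposition. It sets out from 2: SNAr with an excess of commercial 3,4,5,6-tetrabromobenzene-1,2-diol (K2CO3, DMF, 80 °C) should give 3,4,5,6-tetrabromo-2-(2-nitrophenoxy)phenol F1. O-Methylation (MeI, K2CO3, acetone) gives 1,2,3,4-tetrabromo-5-methoxy-6-(2-nitrophenoxy)benzene F2, which prevents a later closure to a dibenzodioxin. Reduction with Fe powder in AcOH gives 2-(2,3,4,5-tetrabromo-6-methoxyphenoxy)aniline F3. Sandmeyer-type bromodeamination (t-BuONO, CuBr2, MeCN) gives 1,2,3,4-tetrabromo-5-(2-bromophenoxy)-6-methoxybenzene F4. BBr3 in CH2Cl2 then cleaves the methyl ether only, and the route comes back at target 8.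

Step 4. Acetate may act as a base at C3'–H of ring B and trigger elimination to an aryne, which would return the bromine to ring A; ligand coupling at bromine may also be slow and unselective between the two rings. The fallback sets out from 6 with a non-basic, soft nucleophile and forms the C–O bond by a different reaction. NaI in MeCN with warming (thermal collapse of the diarylbromonium iodide) should give 1,2,3,4-tetrabromo-5-(2-bromophenoxy)-6-iodobenzene F5. Iodine–magnesium exchange with i-PrMgCl·LiCl in THF at −78 °C, where iodine exchanges before any bromine, gives [2,3,4,5-tetrabromo-6-(2-bromophenoxy)phenyl]magnesium chloride F6. B(OMe)3 traps it as dimethyl [2,3,4,5-tetrabromo-6-(2-bromophenoxy)phenyl]boronate F7. Oxidation of the C–B bond with H2O2/NaOH at 0 °C then gives the phenol, so the route comes back at target 8 without passing through 7.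

Step 1. The doubly ortho-substituted, weakly nucleophilic pentabromophenoxide may add too slowly, so that at the temperature required the fluoronitroarene is consumed by hydrolysis or by dimethylamine from DMF. The fallback sets out from 1 and reverses the demand on the nucleophile by using a far stronger arylating agent. (2-Nitrophenyl)(2,4,6-trimethylphenyl)iodonium trifluoromethanesulfonate F8 is made from 1-iodo-2-nitrobenzene, mesitylene, mCPBA and TfOH in CH2Cl2. It should transfer its electron-poor 2-nitrophenyl group to the potassium salt of 1 (t-BuOK, THF, rt to 40 °C) in a metal-free O-arylation, and the route comes back at 3.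

**Further compounds**
F1 | step 3 | 3,4,5,6-tetrabromo-2-(2-nitrophenoxy)phenol | Oc1c(Br)c(Br)c(Br)c(Br)c1Oc1ccccc1[N+](=O)[O-]
F2 | step 3 | 1,2,3,4-tetrabromo-5-methoxy-6-(2-nitrophenoxy)benzene | COc1c(Br)c(Br)c(Br)c(Br)c1Oc1ccccc1[N+](=O)[O-]
F3 | step 3 | 2-(2,3,4,5-tetrabromo-6-methoxyphenoxy)aniline | COc1c(Br)c(Br)c(Br)c(Br)c1Oc1ccccc1N
F4 | step 3 | 1,2,3,4-tetrabromo-5-(2-bromophenoxy)-6-methoxybenzene | COc1c(Br)c(Br)c(Br)c(Br)c1Oc1ccccc1Br
F5 | step 4 | 1,2,3,4-tetrabromo-5-(2-bromophenoxy)-6-iodobenzene | Ic1c(Br)c(Br)c(Br)c(Br)c1Oc1ccccc1Br
F6 | step 4 | [2,3,4,5-tetrabromo-6-(2-bromophenoxy)phenyl]magnesium chloride | Cl[Mg]c1c(Br)c(Br)c(Br)c(Br)c1Oc1ccccc1Br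
F7 | step 4 | dimethyl [2,3,4,5-tetrabromo-6-(2-bromophenoxy)phenyl]boronate | COB(OC)c1c(Br)c(Br)c(Br)c(Br)c1Oc1ccccc1Br
F8 | step 1 | (2-nitrophenyl)(2,4,6-trimethylphenyl)iodonium trifluoromethanesulfonate | Cc1cc(C)c([I+]c2ccccc2[N+](=O)[O-])c(C)c1.[O-]S(=O)(=O)C(F)(F)F
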